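Each dihydrofuran ring of the target (O1–C2–C3–C3a–C7a and its primed twin) carries an aryl group on C2 and has C3 bonded directly to the benzo carbon C3a: it is a flavanone whose carbonyl carbon has been pushed out of the ring. One treatment with trivalent iodine should shift both ring-fused aryl carbons from C4 to C3 (forming C3–C3a and C3'–C3a') and so contract the two chromanone rings of a C8'–C2 linked, 7-bromo, tetra-O-methyl bis-flavanone, itself made by two enantioselective arylboronic acid additions to chromones, to the trans,trans diester. A Heck reaction, twofold decarboxylative arylation of the extruded ester carbons and demethylation finish the route.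

Key step: step 10

Remarks on the chemistry (assumptions and corrections):
- A 2-hydroxybenzaldehyde has no carbon for C3 of a chromone, so 4-bromo-2-hydroxy-6-methoxybenzaldehyde is first homologated to the methyl ketone (steps 6 and 7).
- The 8-bromochromone is built from 2-bromo-5-methoxyphenol, because bromination of a 2-hydroxy-6-methoxyacetophenone can occur at two activated ring positions.
- The pyridine-oxazoline ligand is assumed to select the same face of a chromone as of a cyclic enone, so the (R)-ligand is used for the 2S centres; if the configuration of the first flavanone proves opposite, the (S)-ligand is used in both additions.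
- The free boronic acid, not a pinacol ester, is prepared for the second conjugate addition, because pinacol esters transmetalate poorly under these conditions.

Step 1
Reactants: 1 2-bromo-5-methoxyphenol; 2 ethyl propiolate
Product: 3 ethyl (E)-3-(2-bromo-5-methoxyphenoxy)prop-2-enoate
Conditions: DABCO (10 mol%), CH2Cl2, 0 °C to rt
Reagents that add atoms: none
Why: Amine-catalysed oxa-Michael addition of phenols to propiolate esters is a standard entry to (E)-3-aryloxyacrylates, and the ortho-bromine of 1 fixes beforehand which carbon becomes C8 of the chromone.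

Step 2
Reactants: 3 ethyl (E)-3-(2-bromo-5-methoxyphenoxy)prop-2-enoate
Product: 4 (E)-3-(2-bromo-5-methoxyphenoxy)prop-2-enoic acid
Conditions: NaOH (2 M aq), EtOH, rt; then aq HCl
Reagents that add atoms: sodium hydroxide, [Na+].[OH-]
Why: Plain ester saponification; the enol ether is a vinylogous carbonate that should tolerate cold aqueous hydroxide, and the free acid is needed for acylium formation.

Step 3
Reactants: 4 (E)-3-(2-bromo-5-methoxyphenoxy)prop-2-enoic acid
Product: 5 8-bromo-5-methoxy-4H-chromen-4-one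
Conditions: P2O5 in MeSO3H (7.7 wt%), 60 °C
Reagents that add atoms: none
Why: Intramolecular Friedel–Crafts acylation of 3-aryloxyacrylic acids in a strong dehydrating acid is a known chromone synthesis (the double bond isomerises under the acid), and the only free position ortho to the ether oxygen, further activated by the methoxy group, places bromine at C8 and methoxy at C5.

Step 4
Reactants: 5 8-bromo-5-methoxy-4H-chromen-4-one; 6 2,4-dimethoxyphenylboronic acid
Product: 7 (2S)-8-bromo-2-(2,4-dimethoxyphenyl)-5-methoxychroman-4-one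
Conditions: Pd(OCOCF3)2 (5 mol%), (R)-t-BuPyOx [(R)-4-tert-butyl-2-(pyridin-2-yl)-4,5-dihydrooxazole] (6 mol%), NH4PF6 (30 mol%), H2O (5 equiv), ClCH2CH2Cl, 60 °C
Reagents that add atoms: none
Why: Conjugate addition of an arylboronic acid to a chromone under divalent palladium with a chiral pyridine-oxazoline ligand forms the C2–aryl bond by enantioselective carbopalladation and protonolysis without touching the aryl bromide (no zerovalent palladium is involved); the new centre (C2 of 7, later C2') is set by the ligand, the (R)-ligand being expected to give S.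

Step 5
Reactants: 7 (2S)-8-bromo-2-(2,4-dimethoxyphenyl)-5-methoxychroman-4-one
Product: 8 [(2S)-2-(2,4-dimethoxyphenyl)-5-methoxy-4-oxochroman-8-yl]boronic acid
Conditions: B2(OH)4 (2 equiv), Pd(OAc)2 (2 mol%), XPhos (4 mol%), KOAc (3 equiv), EtOH, 80 °C
Reagents that add atoms: tetrahydroxydiboron, OB(O)B(O)O
Why: Miyaura-type borylation with tetrahydroxydiboron gives the free boronic acid in one step under a base (KOAc) too weak to enolise the ketone or open the chromanone ring, so the C2 centre should be kept.

Step 6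
Reactants: 9 4-bromo-2-hydroxy-6-methoxybenzaldehyde
Product: 10 1-(4-bromo-2-hydroxy-6-methoxyphenyl)ethan-1-ol (racemic)
Conditions: MeMgBr (3 equiv), THF, 0 °C; aq NH4Cl
Reagents that add atoms: methylmagnesium bromide, C[Mg]Br
Why: Grignard addition to the aldehyde (the first equivalent is consumed by the phenol) supplies the carbon that becomes C3 of the chromone, the aryl bromide being inert to MeMgBr at 0 °C and the new carbinol centre being removed in the next step.

Step 7
Reactants: 10 1-(4-bromo-2-hydroxy-6-methoxyphenyl)ethan-1-ol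
Product: 11 1-(4-bromo-2-hydroxy-6-methoxyphenyl)ethan-1-one
Conditions: MnO2 (activated, excess), CH2Cl2, rt
Reagents that add atoms: none
Why: MnO2 oxidises benzylic alcohols selectively under neutral conditions, and the product is held as the hydrogen-bonded 2-hydroxyaryl ketone.

Step 8
Reactants: 11 1-(4-bromo-2-hydroxy-6-methoxyphenyl)ethan-1-one
Product: 13 7-bromo-5-methoxy-4H-chromen-4-one, via enaminone 12 (not isolated)
Conditions: Me2NCH(OMe)2, toluene, 100 °C; then conc. HCl, CH2Cl2, rt
Reagents that add atoms: N,N-dimethylformamide dimethyl acetal, COC(OC)N(C)C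
Why: Condensation of the methyl ketone with the amide acetal, then acid-induced oxa-Michael addition and loss of dimethylamine, is the standard chromone synthesis from 2-hydroxyacetophenones.

Step 9
Reactants: 8 [(2S)-2-(2,4-dimethoxyphenyl)-5-methoxy-4-oxochroman-8-yl]boronic acid; 13 7-bromo-5-methoxy-4H-chromen-4-one
Product: 14 (2S)-7-bromo-2-[(2S)-2-(2,4-dimethoxyphenyl)-5-methoxy-4-oxochroman-8-yl]-5-methoxychroman-4-one (linked bis-flavanone)
Conditions: Pd(OCOCF3)2 (10 mol%), (R)-t-BuPyOx (12 mol%), NH4PF6 (30 mol%), H2O (5 equiv), ClCH2CH2Cl, 60 °C; 13 in excess (2 equiv)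
Reagents that add atoms: none
Why: The same enantioselective conjugate addition joins C8' to C2; the (R)-ligand should again control the new centre (C2, S) because the existing C2' centre lies three bonds from the reacting carbon, and the 7-bromide is inert to divalent palladium.

Step 10
Reactants: 14 linked bis-flavanone
Product: 16 trans,trans-bis(dihydrobenzofuran) dimethyl diester, via bis(enol ether) 15 (not isolated)
Conditions: PhI(OAc)2 (2.5 equiv), conc. H2SO4, HC(OMe)3, 0 °C to rt
Reagents that add atoms: trimethyl orthoformate, COC(OC)OC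
Why: Acid and orthoformate turn both C4 ketones into methyl enol ethers (15); trivalent iodine then bonds to each C3 anti to the neighbouring C2 aryl group, and iodobenzene leaves as the ring-fused aryl carbon (C4a, C4a') shifts from C4 to C3, the resulting dimethoxycarbenium ions losing a methyl group to give the esters. The closest known reaction is the oxidative ring contraction of single flavanones to trans methyl 2-aryl-2,3-dihydrobenzofuran-3-carboxylates with PhI(OAc)2 or Tl(NO3)3 in trimethyl orthoformate. Each five-membered ring (O1–C2–C3–C3a–C7a and O1'–C2'–C3'–C3a'–C7a') is closed by this 1,2-aryl shift through a bridged, phenonium-like transition state, that is by contraction of the six-membered ring and not by cyclisation of an open chain, forming C3–C3a and C3'–C3a'. C3 and C3' are set by substrate control from C2 and C2': the equatorial C3–I bond of the trans adduct is antiperiplanar to the C4–C4a ring bond, migration inverts C3 and places the ester trans to the aryl group, and a cis ester would in any case epimerise to trans under the acid. The step needs migration of the fused carbon to beat both migration of the C2 aryl group and oxidation of the dimethoxyphenyl ring; the ring oxygen and the methoxy group ortho to each migrating carbon raise its migratory aptitude, the equatorial C2 aryl groups are gauche to the C–I bond and cannot shift, and the enol ethers are by far the most nucleophilic sites. C2 and C2' are not part of the reacting system, so their S configuration should carry through.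

Step 11
Reactants: 16 trans,trans-bis(dihydrobenzofuran) dimethyl diester; 17 4-methoxystyrene
Product: 18 dimethyl diester bearing the (E)-4-methoxystyryl group at C6
Conditions: Pd(OAc)2 (5 mol%), P(o-tol)3 (10 mol%), Et3N, DMF, 100 °C
Reagents that add atoms: none
Why: Mizoroki–Heck coupling of the unhindered C6 bromide with a styrene gives the (E)-stilbene through syn insertion and syn β-hydride elimination, while the ester enolates cannot expel the ring oxygen (the C2–O bond lies in the ring plane, orthogonal to the enolate π system), so C2 and C2' are safe.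

Step 12
Reactants: 18 stilbene dimethyl diester
Product: 19 stilbene diacid
Conditions: LiOH, THF/MeOH/H2O, rt to 40 °C; then aq HCl
Reagents that add atoms: lithium hydroxide, [Li+].[OH-]
Why: Saponification of both methyl esters; any epimerisation at C3 or C3' is harmless because these centres become planar radicals in step 14, and ring opening by β-elimination is disfavoured for the geometric reason given in step 11.

Step 13
Reactants: 19 stilbene diacid
Product: 20 bis(N-acyloxyphthalimide) of 19
Conditions: N-hydroxyphthalimide (2.4 equiv), i-PrN=C=N-i-Pr, DMAP (cat.), CH2Cl2, rt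
Reagents that add atoms: N-hydroxyphthalimide, O=C1c2ccccc2C(=O)N1O
Why: Carbodiimide (Steglich-type) esterification with N-hydroxyphthalimide gives the redox-active esters required for decarboxylative coupling.

Step 14
Reactants: 20 bis(N-acyloxyphthalimide); 21 1-bromo-3,5-dimethoxybenzene
Product: 24 nona-O-methylgnetumontanin B, via (3,5-dimethoxyphenyl)magnesium bromide 22 (not isolated), via (3,5-dimethoxyphenyl)zinc chloride 23 (not isolated)
Conditions: 21, Mg, LiCl, THF, rt; ZnCl2, THF; then 20, NiCl2·glyme (40 mol%), 4,4'-di-tert-butyl-2,2'-bipyridine (80 mol%), THF/DMF, rt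
Reagents that add atoms: none
Why: Nickel-catalysed decarboxylative Negishi-type arylation of redox-active esters: single-electron reduction releases CO2 and the benzylic C3 and C3' radicals, which are captured by arylnickel and coupled on the face opposite the neighbouring C2 or C2' aryl group, so each new aryl group should end trans (also the more stable arrangement), the aryl bromide having been consumed beforehand.

Step 15
Reactants: 24 nona-O-methylgnetumontanin B
Product: 25 gnetumontanin B
Conditions: BBr3 (excess), CH2Cl2, −78 °C to rt; H2O quench at 0 °C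
Reagents that add atoms: none
Why: BBr3 cleaves all nine aryl methyl ethers by Lewis acid–base complexation and bromide attack at methyl, the usual unmasking of permethylated stilbene oligomers; no stereocentre is enolisable, and a benzylic C–O bond that ionised reversibly would re-close to the same trans-dihydrobenzofuran because C3 and C3' stay fixed.

Compound list
1 | 2-bromo-5-methoxyphenol | COc1ccc(Br)c(O)c1 | starting material
2 | ethyl propiolate | CCOC(=O)C#C | starting material
3 | ethyl (E)-3-(2-bromo-5-methoxyphenoxy)prop-2-enoate | CCOC(=O)/C=C/Oc1cc(OC)ccc1Br | intermediate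
4 | (E)-3-(2-bromo-5-methoxyphenoxy)prop-2-enoic acid | OC(=O)/C=C/Oc1cc(OC)ccc1Br | intermediate
5 | 8-bromo-5-methoxy-4H-chromen-4-one | COc1ccc(Br)c2occc(=O)c12 | intermediate
6 | 2,4-dimethoxyphenylboronic acid | COc1ccc(B(O)O)c(OC)c1 | starting material
7 | (2S)-8-bromo-2-(2,4-dimethoxyphenyl)-5-methoxychroman-4-one | COc1ccc(Br)c2O[C@H](c3ccc(OC)cc3OC)CC(=O)c12 | intermediate
8 | [(2S)-2-(2,4-dimethoxyphenyl)-5-methoxy-4-oxochroman-8-yl]boronic acid | COc1ccc(B(O)O)c2O[C@H](c3ccc(OC)cc3OC)CC(=O)c12 | intermediate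
9 | 4-bromo-2-hydroxy-6-methoxybenzaldehyde | COc1cc(Br)cc(O)c1C=O | starting material
10 | 1-(4-bromo-2-hydroxy-6-methoxyphenyl)ethan-1-ol (racemic) | COc1cc(Br)cc(O)c1C(C)O | intermediate
11 | 1-(4-bromo-2-hydroxy-6-methoxyphenyl)ethan-1-one | COc1cc(Br)cc(O)c1C(C)=O | intermediate
12 | (E)-1-(4-bromo-2-hydroxy-6-methoxyphenyl)-3-(dimethylamino)prop-2-en-1-one | COc1cc(Br)cc(O)c1C(=O)/C=C/N(C)C | intermediate
13 | 7-bromo-5-methoxy-4H-chromen-4-one | COc1cc(Br)cc2occc(=O)c12 | intermediate
14 | (2S)-7-bromo-2-[(2S)-2-(2,4-dimethoxyphenyl)-5-methoxy-4-oxochroman-8-yl]-5-methoxychroman-4-one | O=C1C[C@@H](c3ccc(OC)c4c3O[C@H](c3ccc(OC)cc3OC)CC4=O)Oc2cc(Br)cc(OC)c12 | intermediate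
15 | (2S)-7-bromo-2-[(2S)-2-(2,4-dimethoxyphenyl)-4,5-dimethoxy-2H-chromen-8-yl]-4,5-dimethoxy-2H-chromene | COC1=C[C@@H](c3ccc(OC)c4c3O[C@H](c3ccc(OC)cc3OC)C=C4OC)Oc2cc(Br)cc(OC)c12 | intermediate
16 | dimethyl (2S,2'S,3S,3'S)-6-bromo-2'-(2,4-dimethoxyphenyl)-4,4'-dimethoxy-2,2',3,3'-tetrahydro-2,7'-bi-1-benzofuran-3,3'-dicarboxylate | Brc1cc(OC)c2c(c1)O[C@H](c1ccc(OC)c3c1O[C@H](c1ccc(OC)cc1OC)[C@H]3C(=O)OC)[C@H]2C(=O)OC | intermediate
17 | 4-methoxystyrene | C=Cc1ccc(OC)cc1 | starting material
18 | dimethyl (2S,2'S,3S,3'S)-2'-(2,4-dimethoxyphenyl)-4,4'-dimethoxy-6-[(E)-2-(4-methoxyphenyl)ethenyl]-2,2',3,3'-tetrahydro-2,7'-bi-1-benzofuran-3,3'-dicarboxylate | COc1ccc(/C=C/c2cc(OC)c3c(c2)O[C@H](c2ccc(OC)c4c2O[C@H](c2ccc(OC)cc2OC)[C@H]4C(=O)OC)[C@H]3C(=O)OC)cc1 | intermediate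
19 | (2S,2'S,3S,3'S)-2'-(2,4-dimethoxyphenyl)-4,4'-dimethoxy-6-[(E)-2-(4-methoxyphenyl)ethenyl]-2,2',3,3'-tetrahydro-2,7'-bi-1-benzofuran-3,3'-dicarboxylic acid | COc1ccc(/C=C/c2cc(OC)c3c(c2)O[C@H](c2ccc(OC)c4c2O[C@H](c2ccc(OC)cc2OC)[C@H]4C(=O)O)[C@H]3C(=O)O)cc1 | intermediate
20 | bis(1,3-dioxoisoindolin-2-yl) ester of 19 | COc1ccc(/C=C/c2cc(OC)c3c(c2)O[C@H](c2ccc(OC)c4c2O[C@H](c2ccc(OC)cc2OC)[C@H]4C(=O)ON2C(=O)c4ccccc4C2=O)[C@H]3C(=O)ON2C(=O)c3ccccc3C2=O)cc1 | intermediate
21 | 1-bromo-3,5-dimethoxybenzene | COc1cc(Br)cc(OC)c1 | starting material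
22 | (3,5-dimethoxyphenyl)magnesium bromide | COc1cc([Mg]Br)cc(OC)c1 | intermediate
23 | (3,5-dimethoxyphenyl)zinc chloride | COc1cc([Zn]Cl)cc(OC)c1 | intermediate
24 | (2S,2'S,3S,3'S)-2'-(2,4-dimethoxyphenyl)-3,3'-bis(3,5-dimethoxyphenyl)-4,4'-dimethoxy-6-[(E)-2-(4-methoxyphenyl)ethenyl]-2,2',3,3'-tetrahydro-2,7'-bi-1-benzofuran | COc1ccc(/C=C/c2cc(OC)c3c(c2)O[C@H](c2ccc(OC)c4c2O[C@H](c2ccc(OC)cc2OC)[C@H]4c2cc(OC)cc(OC)c2)[C@H]3c2cc(OC)cc(OC)c2)cc1 | intermediate
25 | gnetumontanin B, (2S,2'S,3S,3'S)-2'-(2,4-dihydroxyphenyl)-3,3'-bis(3,5-dihydroxyphenyl)-6-[(E)-2-(4-hydroxyphenyl)ethenyl]-2,2',3,3'-tetrahydro-2,7'-bi-1-benzofuran-4,4'-diol | Oc1ccc(/C=C/c2cc(O)c3c(c2)O[C@H](c2ccc(O)c4c2O[C@H](c2ccc(O)cc2O)[C@H]4c2cc(O)cc(O)c2)[C@H]3c2cc(O)cc(O)c2)cc1 | target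

Total step count: 15 steps.
Longest linear sequence: 12 steps (steps 1–5 and 9–15, from 2-bromo-5-methoxyphenol).

Steps most likely to fail

Step 10. The oxidant may attack the electron-rich 2,4-dimethoxyphenyl ring, that ring may migrate from C2' to C3' in place of the fused carbon, or the strong acid may ionise the C2'–O bond and erode its configuration. The fallback sets out from 14 and forms the same two bonds by a Wolff ring contraction, without acid or an electrophilic oxidant. Double enolisation (LiN(SiMe3)2, THF, −78 °C) and acylation with 2,2,2-trifluoroethyl trifluoroacetate should give the bis(3-trifluoroacetyl) bis-flavanone F1. Detrifluoroacetylative diazo transfer (MsN3, Et3N, H2O, MeCN) then gives the bis(3-diazo) bis-flavanone F2. Irradiation (350 nm) in MeOH moves C4a and C4a' to the carbene carbons, and the ketenes are trapped as the diester epimer mixture F3. NaOMe in MeOH equilibrates F3 to the trans,trans diester, where the route is rejoined at 16.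

Step 9. Protodeboronation of the electron-rich, ortho-alkoxy boronic acid may outrun transmetalation, and insertion of the chromone into the hindered aryl–palladium bond may be slow. The fallback sets out from 8, which is converted with KHF2 in MeOH/H2O into the potassium trifluoroborate F4, a slow-release aryl source. F4 is added to 13 in a Hayashi–Miyaura reaction under monovalent rhodium ([RhCl(C2H4)2]2 with the enantiomer of a chiral bicyclo[2.2.2]octadiene ligand that delivers the 2S product, dioxane/H2O, 80 °C), a catalyst class that accepts ortho-substituted aryl groups more readily. The route is rejoined at 14.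

Step 15. The Lewis acid may ionise the benzylic C2–O and C2'–O bonds, whose aryl groups carry ortho and para oxygens, leading to elimination; HBr may also add to the stilbene during the long exposure that nine ethers require. The fallback sets out from 19, where each C2 cation would be destabilised by the adjacent carboxyl carbon and only five ethers are present.
- BBr3 in CH2Cl2 (−78 to 0 °C) should give the pentaphenol diacid F5.
- Ac2O/pyridine followed by aqueous work-up gives the pentaacetate diacid F6.
- N-hydroxyphthalimide and i-PrN=C=N-i-Pr give the bis(N-acyloxyphthalimide) F7.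
- 5-Bromoresorcinol (Oc1cc(Br)cc(O)c1, purchased) is silylated (t-BuMe2SiCl, imidazole, DMF) to 1-bromo-3,5-bis(tert-butyldimethylsilyloxy)benzene F8.
- F8 is converted by Mg/LiCl into the arylmagnesium bromide F9 and by ZnCl2 into the arylzinc chloride F10.
- Coupling of F10 with F7 under the conditions of step 14 gives the pentaacetate tetrasilyl ether F11.
- K2CO3 in degassed MeOH at rt removes the acetates and the aryl silyl ethers without any acid, and the route is rejoined at 25.

Further compounds
F1 | step 10 | (2S)-7-bromo-2-[(2S)-2-(2,4-dimethoxyphenyl)-5-methoxy-4-oxo-3-(trifluoroacetyl)chroman-8-yl]-5-methoxy-3-(trifluoroacetyl)chroman-4-one (C3 and C3' unassigned) | O=C1C(C(=O)C(F)(F)F)[C@@H](c3ccc(OC)c4c3O[C@H](c3ccc(OC)cc3OC)C(C(=O)C(F)(F)F)C4=O)Oc2cc(Br)cc(OC)c12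
F2 | step 10 | (2R)-7-bromo-3-diazo-2-[(2R)-3-diazo-2-(2,4-dimethoxyphenyl)-5-methoxy-4-oxochroman-8-yl]-5-methoxychroman-4-one | O=C1C(=[N+]=[N-])[C@@H](c3ccc(OC)c4c3O[C@H](c3ccc(OC)cc3OC)C(=[N+]=[N-])C4=O)Oc2cc(Br)cc(OC)c12
F3 | step 10 | dimethyl (2S,2'S)-6-bromo-2'-(2,4-dimethoxyphenyl)-4,4'-dimethoxy-2,2',3,3'-tetrahydro-2,7'-bi-1-benzofuran-3,3'-dicarboxylate, mixture of C3 and C3' epimers | Brc1cc(OC)c2c(c1)O[C@H](c1ccc(OC)c3c1O[C@H](c1ccc(OC)cc1OC)C3C(=O)OC)C2C(=O)OC
F4 | step 9 | potassium [(2S)-2-(2,4-dimethoxyphenyl)-5-methoxy-4-oxochroman-8-yl]trifluoroborate | COc1ccc([B-](F)(F)F)c2O[C@H](c3ccc(OC)cc3OC)CC(=O)c12.[K+]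
F5 | step 15 | (2S,2'S,3S,3'S)-2'-(2,4-dihydroxyphenyl)-4,4'-dihydroxy-6-[(E)-2-(4-hydroxyphenyl)ethenyl]-2,2',3,3'-tetrahydro-2,7'-bi-1-benzofuran-3,3'-dicarboxylic acid | Oc1ccc(/C=C/c2cc(O)c3c(c2)O[C@H](c2ccc(O)c4c2O[C@H](c2ccc(O)cc2O)[C@H]4C(=O)O)[C@H]3C(=O)O)cc1
F6 | step 15 | pentaacetate of F5 | CC(=O)Oc1ccc(/C=C/c2cc(OC(C)=O)c3c(c2)O[C@H](c2ccc(OC(C)=O)c4c2O[C@H](c2ccc(OC(C)=O)cc2OC(C)=O)[C@H]4C(=O)O)[C@H]3C(=O)O)cc1
F7 | step 15 | bis(1,3-dioxoisoindolin-2-yl) ester of F6 | CC(=O)Oc1ccc(/C=C/c2cc(OC(C)=O)c3c(c2)O[C@H](c2ccc(OC(C)=O)c4c2O[C@H](c2ccc(OC(C)=O)cc2OC(C)=O)[C@H]4C(=O)ON2C(=O)c4ccccc4C2=O)[C@H]3C(=O)ON2C(=O)c3ccccc3C2=O)cc1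
F8 | step 15 | 1-bromo-3,5-bis(tert-butyldimethylsilyloxy)benzene | CC(C)(C)[Si](C)(C)Oc1cc(Br)cc(O[Si](C)(C)C(C)(C)C)c1
F9 | step 15 | [3,5-bis(tert-butyldimethylsilyloxy)phenyl]magnesium bromide | CC(C)(C)[Si](C)(C)Oc1cc([Mg]Br)cc(O[Si](C)(C)C(C)(C)C)c1
F10 | step 15 | [3,5-bis(tert-butyldimethylsilyloxy)phenyl]zinc chloride | CC(C)(C)[Si](C)(C)Oc1cc([Zn]Cl)cc(O[Si](C)(C)C(C)(C)C)c1
F11 | step 15 | penta-O-acetyl-tetra-O-(tert-butyldimethylsilyl)gnetumontanin B (acetates on the styryl, C4, C4' and 2,4-dioxyphenyl oxygens; silyl ethers on the two 3,5-dioxyphenyl rings) | CC(=O)Oc1ccc(/C=C/c2cc(OC(C)=O)c3c(c2)O[C@H](c2ccc(OC(C)=O)c4c2O[C@H](c2ccc(OC(C)=O)cc2OC(C)=O)[C@H]4c2cc(O[Si](C)(C)C(C)(C)C)cc(O[Si](C)(C)C(C)(C)C)c2)[C@H]3c2cc(O[Si](C)(C)C(C)(C)C)cc(O[Si](C)(C)C(C)(C)C)c2)cc1
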